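The summer run is the close neighbour of north-east: the same racemate, the same impurity and the same 40 h feed, but 42 mM of coupling partner against 30.0 mM. It ended at an excess of 41.8 %.

the same everywhere: left-handed substrate 33 mM; right-handed substrate 33 mM

| run | coupling partner | protic impurity | remark | time |
|---|---|---|---|---|
| summer | 42 mM (fed, over 40 h) | 6.6 mM | run made earlier |  |
| north-east | 30.0 mM (fed, over 40 h) | 6.60 mM |  | 40 h |
| south-east | 100 mM (fed, over 40 h) | 6.60 mM |  | 40 h |
| north | 300 mM (fed, over 40 h) | 6.60 mM |  | 40 h |
| west | 800 mM (fed, over 40 h) | 6.60 mM |  | 40 h |
| north-west | 2500 mM (fed, over 40 h) | 6.60 mM |  | 40 h |

summer run (percent of the left-handed substrate and right-handed substrate together charged)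

| time / h | left-handed product / % | right-handed product / % |
|---|---|---|
| 2.50 | 0.4 | 0 |
| 8.00 | 5.1 | 3.8 |
| 15.0 | 10.6 | 4.5 |
| 20.0 | 16.9 | 4.1 |
| 30.0 | 24.0 | 7.6 |
| 40.0 | 32.4 | 13.3 |

(scatter of a reading: 1 percentage point)

- coupling partner is single-handed; left-handed substrate and right-handed substrate are mirror images of each other, charged as a racemate, each of them at the stated concentration
- a step back or a flat step of under half a point counts as no turn
- an excess is the difference of the two amounts in percent of their sum
- "hardly changes" means that all values lie within two and a half points (for a concentration: within two and a half percent of the largest)
- the handed part of coupling partner does not stay in what it makes, so the products of the two hands are mirror images too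

- excess of left-handed product over right-handed product at the end for north-east, south-east, north, west, north-west, in this order
- how the row runs (rises, then falls / hardly changes / falls, then rises / falls all the way / rises all the way)

Both hands react with the same coupling partner. If each rate is first order in that one concentration, it cancels from their ratio, however the feed moves it. The last summer reading gives 3.38, the selectivity factor: the logarithm of the fraction of left-handed substrate remaining over that of the right-handed. It is a reading with a scatter of 1 percentage point on each product, and the readings at 30.0 h give 3.97.

As an estimate of my own, which the readings do not show, I charge the impurity its whole 6.60 mM of partner. That leaves 35.4 mM for the hands in the summer flask and 23.4 mM in north-east. The summer flask reached 45.7 % conversion of both hands together. In north-east the partner is the limiting reagent, with 30.0 mM against 66.0 mM of substrate, and my estimated share for the hands amounts to a conversion of 35.5 %, lower than the summer figure, so I expect a higher excess in north-east. Spending it wholly under the selectivity factor leaves 80.6 % of the right-handed substrate, so my excess is 45.2 %. With larger charges I expect the excess to fall towards zero as both hands are consumed.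

The forecast gives 50 %, 11 %, 0.1 %, 0 % and 0 %, a row that falls all the way, on the ground that “Plain kinetic resolution fits the summer run”. Its first value stands above mine, and its ratio of 3.7 above my 3.38.

The flasks give 43.3 %, 13.1 %, 0.00539 %, 0 % and 0 %, and the row falls all the way.

    coupling partner + protic impurity → quenched reagent (k = 19.0 /M/h)
    coupling partner → decomposition product (k = 1.50 × 10⁻⁵ /h)
    coupling partner + right-handed substrate → right-handed product (k = 2.40 /M/h)
    coupling partner + left-handed substrate → left-handed product (k = 7.40 /M/h)

In north-east the impurity and both hands drew on the fed partner side by side, the impurity standing at 53.1 % of its charge at 20.0 h and 19.8 % at 40.0 h, with 10 % of the partner's charge unused at the end. There 81 % of the right-handed substrate remained, which under 3.38 gives 50.1 % of the left-handed substrate against 53 % found. In south-east the impurity was down to 6.35 % by 20.0 h, and the partner rose from 12.4 % to 35.8 % of its charge while the hands ran on; 24 % of the right-handed substrate remaining gives 0.829 % of the left-handed substrate against 1.3 % found.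

The runs are simulated for an exercise, noise included.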